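**Retrosynthetic overview**
- The plan rests on ring B. Its ether carbon C1 lies between C2–OH and C6–OH, with the chain at C4. C2 and C6 are carried as formyl groups, which first activate a C1–F bond and are later exchanged for oxygen.
- Last disconnections: the ring A O–CH3 bond, then both ring B C(aryl)–CHO bonds by a double Baeyer–Villiger oxidation of a macrocyclic 2-aryloxyisophthalaldehyde.
- Rings A and B are bought. The only ring formed is the 20-membered macrocycle, closed at the ring A O–ring B C1 bond by fluoride-triggered SNAr of a silyl ether on a 2-fluoroisophthalaldehyde.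
- The C12 tether comes from dodeca-1,11-diene by two hydroboration/B-alkyl Suzuki–Miyaura couplings, first to the ring A bromide and then to the ring B bromide with its aldehydes masked as dioxolanes.
- The ring B bromide comes from 5-bromo-2-fluoro-1,3-dimethylbenzene by benzylic tetrabromination, hydrolysis and acetalisation.

Key step: step 9

Remark on locants: ring A is the 1,3,5-trisubstituted ring (O-substituent, ether oxygen, chain). Ring B is the tetrasubstituted ring (C1 ether carbon, C2/C6 flanking positions, C4 chain).

Remark on the chemistry: the ring A phenol is taken from commercial 3-bromo-5-methoxyphenol and carried as a triisopropylsilyl ether. In this way no thiolate or Lewis-acid demethylation is run next to the aryl fluoride or the acetals.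

**Step 1**
Reactants: 1 5-bromo-2-fluoro-1,3-dimethylbenzene
Product: 2 5-bromo-1,3-bis(dibromomethyl)-2-fluorobenzene
Conditions: NBS (4.6 equiv), AIBN (0.1 equiv), PhCF3, reflux, visible-light lamp
Reagents that add atoms: N-bromosuccinimide, O=C1CCC(=O)N1Br
Why: Wohl–Ziegler radical bromination should take each benzylic methyl to the dibromomethyl stage and stop there, because a third bromination is sterically and electronically disfavoured and the ring C–Br and C–F bonds are inert to bromine radicals.

**Step 2**
Reactants: 2 5-bromo-1,3-bis(dibromomethyl)-2-fluorobenzene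
Product: 3 5-bromo-2-fluorobenzene-1,3-dicarbaldehyde
Conditions: AgNO3 (4.4 equiv), acetone/H2O 4:1, reflux, dark
Reagents that add atoms: water, O
Why: Silver-assisted hydrolysis of the benzal dibromides gives bromohydrins that collapse to the aldehydes, and the acidic, weakly nucleophilic medium should leave the newly activated C–F bond intact.

**Step 3**
Reactants: 3 5-bromo-2-fluorobenzene-1,3-dicarbaldehyde
Product: 4 2,2'-(5-bromo-2-fluorobenzene-1,3-diyl)bis(1,3-dioxolane)
Conditions: HOCH2CH2OH (6 equiv), p-TsOH·H2O (5 mol%), toluene, Dean–Stark, reflux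
Reagents that add atoms: ethylene glycol, OCCO
Why: Acid-catalysed acetalisation with azeotropic water removal masks both aldehydes, which switches off the activation of fluorine and shields the carbonyls from borane and aqueous base in the coupling.

**Step 4**
Reactants: 5 3-bromo-5-methoxyphenol
Product: 6 (3-bromo-5-methoxyphenoxy)tri(propan-2-yl)silane
Conditions: TIPSCl (1.2 equiv), imidazole (2.5 equiv), DMF, rt
Reagents that add atoms: chlorotri(propan-2-yl)silane, CC(C)[Si](Cl)(C(C)C)C(C)C
Why: Imidazole-promoted O-silylation of a phenol gives a bulky silyl ether that withstands borane, aqueous phosphate and dilute acid but is cleaved by fluoride.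

**Step 5**
Reactants: 7 dodeca-1,11-diene; 6 (3-bromo-5-methoxyphenoxy)tri(propan-2-yl)silane
Product: 9 [3-(dodec-11-en-1-yl)-5-methoxyphenoxy]tri(propan-2-yl)silane, via 9-(dodec-11-en-1-yl)-9-borabicyclo[3.3.1]nonane 8 (not isolated)
Conditions: 7 (4 equiv), 9-BBN (0.5 M in THF, 1.1 equiv relative to 6), 0 °C → rt; then 6, PdCl2(dppf) (4 mol%), K3PO4 (3 M aq, 3 equiv), THF, 55 °C; excess 7 recovered on chromatography
Reagents that add atoms: 9-borabicyclo[3.3.1]nonane, B1C2CCCC1CCC2 (its boron cage is held only by intermediate 8; product 9 keeps one hydrogen)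
Why: Anti-Markovnikov hydroboration with 9-BBN in a large excess of diene should give mainly the mono-borane, which undergoes B-alkyl Suzuki–Miyaura coupling with the aryl bromide faster than the unactivated alkenes can react in a Heck manner.

**Step 6**
Reactants: 9 [3-(dodec-11-en-1-yl)-5-methoxyphenoxy]tri(propan-2-yl)silane; 4 2,2'-(5-bromo-2-fluorobenzene-1,3-diyl)bis(1,3-dioxolane)
Product: 11 2,2'-{2-fluoro-5-[12-(3-methoxy-5-{[tri(propan-2-yl)silyl]oxy}phenyl)dodecyl]benzene-1,3-diyl}bis(1,3-dioxolane), via ring A dodecyl-9-BBN borane 10 (not isolated)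
Conditions: 9, 9-BBN (0.5 M in THF, 1.4 equiv), rt; then 4 (1.0 equiv), PdCl2(dppf) (5 mol%), K3PO4 (3 M aq, 3 equiv), THF, 55 °C
Reagents that add atoms: 9-borabicyclo[3.3.1]nonane, B1C2CCCC1CCC2 (its boron cage is held only by intermediate 10; product 11 keeps one hydrogen)
Why: Terminal-selective 9-BBN hydroboration followed by B-alkyl Suzuki–Miyaura coupling at the unhindered C–Br of 4 forms the ring B C4–CH2 bond, with the acetals, the silyl ether and the unactivated C–F bond inert under these conditions.

**Step 7**
Reactants: 11 open-chain bis-dioxolane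
Product: 12 2-fluoro-5-[12-(3-methoxy-5-{[tri(propan-2-yl)silyl]oxy}phenyl)dodecyl]benzene-1,3-dicarbaldehyde
Conditions: 1 M HCl aq/THF 1:3, rt
Reagents that add atoms: water, O
Why: Acid-catalysed acetal hydrolysis frees both aldehydes, while the aryl triisopropylsilyl ether survives dilute acid and so prevents both acid-induced condensation of ring A with the aldehydes and premature etherification.

**Step 8**
Reactants: 12 open-chain fluoro dialdehyde silyl ether
Product: 14 macrocyclic diaryl ether dialdehyde (20-membered ring; ring A methoxy; ring B C2 and C6 formyl; twelve CH2 groups from ring A to ring B C4), via cesium phenoxide 13 (not isolated)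
Conditions: CsF (5 equiv, flame-dried), 4 Å MS, DMF, 60 °C; 12 added by syringe pump over 12 h to a final 2 mM
Reagents that add atoms: cesium fluoride, [Cs+].[F-] (its cation is held only by intermediate 13)
Why: Fluoride strips the silyl group, and the resulting phenoxide attacks ring B C1, whose fluorine is activated by both ortho formyl groups through a Meisenheimer adduct (macrocyclising SNAr etherification); slow addition and slow phenoxide release at millimolar concentration should favour ring closure over oligomers.

**Step 9**
Reactants: 14 macrocyclic diaryl ether dialdehyde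
Product: 16 ring A monomethyl ether of the target (ring B C2-OH and C6-OH free), via macrocyclic bis-formate 15 (not isolated)
Conditions: mCPBA (2.6 equiv), NaHCO3 (6 equiv, solid), CH2Cl2, 0 °C → rt; aq. Na2SO3 wash, concentrate; then K2CO3 (0.3 equiv), MeOH, Ar, 0 °C → rt; dilute HCl
Reagents that add atoms: 3-chloroperbenzoic acid, OOC(=O)c1cccc(Cl)c1
Why: Each formyl group on ring B adds the peracid to give a Criegee-type tetrahedral adduct, and the attached ring carbon (C2, then C6) shifts to the proximal peroxide oxygen as 3-chlorobenzoate departs, which makes the C2–O and C6–O bonds as aryl formates. The closest known reaction type is the Baeyer–Villiger (Dakin-type) oxidation of ortho- or para-alkoxy- and aryloxybenzaldehydes to phenol formates, here run twice on one ring. No ring is closed and no stereocentre is created. The step needs aryl rather than hydride migration at both aldehydes; the C1 ether oxygen, ortho to both migrating carbons, stabilises the developing positive charge, and the first insertion replaces an acceptor by a donor, so the second should be easier. Reaction at the aldehydes rather than at electron-rich ring A is secured by the solid bicarbonate buffer, low temperature and near-stoichiometric peracid. Catalytic carbonate in methanol under argon then transesterifies both labile formates and frees the two phenols.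

**Step 10**
Reactants: 16 ring A monomethyl ether of the target
Product: 17 target CNP0314249.0
Conditions: BBr3 (5 equiv), CH2Cl2, −78 °C → 0 °C; then ice/H2O
Reagents that add atoms: none
Why: Lewis-acid aryl methyl ether cleavage proceeds by boron coordination to the methoxy oxygen and bromide attack on the methyl carbon, and it leaves the diaryl ether C–O bonds untouched because neither aryl carbon can undergo SN2 displacement.

**Compound list**
1 | 5-bromo-2-fluoro-1,3-dimethylbenzene | Cc1cc(Br)cc(C)c1F | starting material
2 | 5-bromo-1,3-bis(dibromomethyl)-2-fluorobenzene | Fc1c(C(Br)Br)cc(Br)cc1C(Br)Br | intermediate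
3 | 5-bromo-2-fluorobenzene-1,3-dicarbaldehyde | O=Cc1cc(Br)cc(C=O)c1F | intermediate
4 | 2,2'-(5-bromo-2-fluorobenzene-1,3-diyl)bis(1,3-dioxolane) | Fc1c(C2OCCO2)cc(Br)cc1C3OCCO3 | intermediate
5 | 3-bromo-5-methoxyphenol | COc1cc(O)cc(Br)c1 | starting material
6 | (3-bromo-5-methoxyphenoxy)tri(propan-2-yl)silane | COc1cc(Br)cc(O[Si](C(C)C)(C(C)C)C(C)C)c1 | intermediate
7 | dodeca-1,11-diene | C=CCCCCCCCCCC=C | starting material
8 | 9-(dodec-11-en-1-yl)-9-borabicyclo[3.3.1]nonane | C=CCCCCCCCCCCB1C2CCCC1CCC2 | intermediate
9 | [3-(dodec-11-en-1-yl)-5-methoxyphenoxy]tri(propan-2-yl)silane | C=CCCCCCCCCCCc1cc(OC)cc(O[Si](C(C)C)(C(C)C)C(C)C)c1 | intermediate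
10 | 9-[12-(3-methoxy-5-{[tri(propan-2-yl)silyl]oxy}phenyl)dodecyl]-9-borabicyclo[3.3.1]nonane | COc1cc(CCCCCCCCCCCCB2C3CCCC2CCC3)cc(O[Si](C(C)C)(C(C)C)C(C)C)c1 | intermediate
11 | 2,2'-{2-fluoro-5-[12-(3-methoxy-5-{[tri(propan-2-yl)silyl]oxy}phenyl)dodecyl]benzene-1,3-diyl}bis(1,3-dioxolane) | COc1cc(CCCCCCCCCCCCc2cc(C3OCCO3)c(F)c(C3OCCO3)c2)cc(O[Si](C(C)C)(C(C)C)C(C)C)c1 | intermediate
12 | 2-fluoro-5-[12-(3-methoxy-5-{[tri(propan-2-yl)silyl]oxy}phenyl)dodecyl]benzene-1,3-dicarbaldehyde | COc1cc(CCCCCCCCCCCCc2cc(C=O)c(F)c(C=O)c2)cc(O[Si](C(C)C)(C(C)C)C(C)C)c1 | intermediate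
13 | cesium 3-[12-(4-fluoro-3,5-diformylphenyl)dodecyl]-5-methoxyphenoxide | COc1cc([O-])cc(CCCCCCCCCCCCc2cc(C=O)c(F)c(C=O)c2)c1.[Cs+] | intermediate
14 | macrocyclic diaryl ether dialdehyde (ring A methoxy; ring B C2 and C6 formyl) | COc1cc2cc(c1)Oc1c(C=O)cc(cc1C=O)CCCCCCCCCCCC2 | intermediate
15 | macrocyclic bis-formate (ring B C2 and C6 formyloxy) | COc1cc2cc(c1)Oc1c(OC=O)cc(cc1OC=O)CCCCCCCCCCCC2 | intermediate
16 | ring A monomethyl ether of the target | COc1cc2cc(c1)Oc1c(O)cc(cc1O)CCCCCCCCCCCC2 | intermediate
17 | CNP0314249.0 (macrocyclic diaryl ether triol) | Oc1cc2cc(c1)Oc1c(O)cc(cc1O)CCCCCCCCCCCC2 | target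

**Step count**
Total step count: 10.
Longest linear sequence: 8 (steps 1, 2, 3, 6, 7, 8, 9, 10). The ring A branch (steps 4 and 5) joins at step 6.

**Steps most likely to fail**

Step 9. Hydride migration in the Criegee adduct may compete with aryl migration and lead to carboxylic acids. During the first insertion ring B still carries an electron-withdrawing formyl group, and the crowded ether oxygen is twisted and donates only weakly. Slow oxidation of ring A by surplus peracid is a second concern.

The fallback removes the hydride from the competition and sets out from 14: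
- MeMgBr (THF, −78 °C) would add to both formyl groups to give the bis(1-hydroxyethyl) macrocycle F1, a diastereomer mixture of no consequence.
- Dess–Martin periodinane would oxidise it to the 2,6-diacetyl macrocycle F2.
- Baeyer–Villiger oxidation of these aryl methyl ketones (mCPBA, catalytic CF3CO2H, CH2Cl2), where aryl migrates in preference to methyl, would give the macrocyclic bis-acetate F3.
- K2CO3 in MeOH then comes back to the route at 16.

Step 8. Intermolecular etherification may outrun ring closure and cause oligomerisation, or adventitious hydroxide may attack ring B C1.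

The fallback makes the crowded ether between two molecules and closes the ring at carbon instead. It sets out from 9 and 3:
- CsF in DMF at rt would join them to the open-chain bromo diaryl ether dialdehyde F4.
- Ethylene glycol/p-TsOH would give the open-chain bromo bis-dioxolane F5.
- 9-BBN would give the tethered alkylborane F6.
- Slow addition of F6 to PdCl2(dppf)/K3PO4 in THF/H2O would close the ring at the ring B C4–CH2 bond by an intramolecular B-alkyl Suzuki–Miyaura coupling, giving the macrocyclic bis-dioxolane F7.
- 1 M HCl/THF then comes back to the route at 14.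

Step 5. A second hydroboration of the same diene molecule, or Heck-type arylation of the surplus alkene, may erode the mono-functionalisation of two identical chain ends.

The fallback uses a chain whose ends already differ and sets out from 6:
- Mg in THF would give the arylmagnesium bromide F8.
- Alkylation of F8 with commercial 12-bromododec-1-ene (C=CCCCCCCCCCCBr) under Li2CuCl4 catalysis (THF, 0 °C → rt) comes back to the route at 9.

**Further compounds**
F1 | step 9 | bis(1-hydroxyethyl) macrocycle (ring B C2 and C6; mixture of diastereomers) | COc1cc2cc(c1)Oc1c(C(C)O)cc(cc1C(C)O)CCCCCCCCCCCC2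
F2 | step 9 | 2,6-diacetyl macrocycle | COc1cc2cc(c1)Oc1c(C(C)=O)cc(cc1C(C)=O)CCCCCCCCCCCC2
F3 | step 9 | macrocyclic bis-acetate | COc1cc2cc(c1)Oc1c(OC(C)=O)cc(cc1OC(C)=O)CCCCCCCCCCCC2
F4 | step 8 | 5-bromo-2-[3-(dodec-11-en-1-yl)-5-methoxyphenoxy]benzene-1,3-dicarbaldehyde | C=CCCCCCCCCCCc1cc(OC)cc(Oc2c(C=O)cc(Br)cc2C=O)c1
F5 | step 8 | 2,2'-{5-bromo-2-[3-(dodec-11-en-1-yl)-5-methoxyphenoxy]benzene-1,3-diyl}bis(1,3-dioxolane) | C=CCCCCCCCCCCc1cc(OC)cc(Oc2c(C3OCCO3)cc(Br)cc2C4OCCO4)c1
F6 | step 8 | 9-BBN adduct of F5 at the terminal carbon | COc1cc(CCCCCCCCCCCCB2C3CCCC2CCC3)cc(Oc2c(C3OCCO3)cc(Br)cc2C4OCCO4)c1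
F7 | step 8 | macrocyclic bis-dioxolane | COc1cc2cc(c1)Oc1c(C3OCCO3)cc(cc1C4OCCO4)CCCCCCCCCCCC2
F8 | step 5 | (3-methoxy-5-{[tri(propan-2-yl)silyl]oxy}phenyl)magnesium bromide | COc1cc([Mg]Br)cc(O[Si](C(C)C)(C(C)C)C(C)C)c1
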